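**Plan**
- Retrosynthetic cuts: C12'–C15' (Suzuki–Miyaura), C8–C9 at the butenolide α-carbon (Suzuki–Miyaura), C6'–C7' (Stille), the butenolide C10–C11/O–C11 bonds (Sonogashira–lactonisation) and, last, the C6–O bridge bond of the 7-oxabicyclo[2.2.1]heptane.
- Enabling feature: the ether oxygen spans C3 and C6 across the cyclohexane, and the C5 hydroxyl is vicinal and trans to the C6–O bond. This is the outcome of an axial C3–OH opening a 5,6-epoxide at its allylic carbon C6, so the precursor is the trans-3-hydroxy-5,6-epoxide, and one C–O bond closes the oxolane O–C3–C2–C1–C6 (and with it the bicycle).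
- Forward order: diol ring from ketoisophorone → enol triflate → trienylboronate 13; butenolide linchpin 17 from dibromoacrylic acid and the enynol; epoxy end group from (−)-actinol joined to 17; the oxygen bridge is then closed as the last ring; iodo-olefination; final coupling with 13.
- Stereochemistry: C3' by asymmetric transfer hydrogenation, C4' by hydroxyl-directed epoxidation; C3 from actinol, C5/C6 by Sharpless epoxidation with C6 inverted in the key step. Alkene geometry comes from the commercial (E)-enynol, anti-oxymetalation (Z-ylidene), E-selective olefinations and stereoretentive couplings.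

Key step: step 23

Remark: carotenoid locants are used in the explanations (ring C1–C6, chain C7–C15, primes for the diol half); ketone 4 and silyl ether 5 are carried as epimer mixtures at the methyl-bearing carbon, which becomes sp2 in step 5.
Remark: compounds 1, 8, 14 and 18 are taken as the commercially available starting materials; the route is a proposal and no step has been run.

Step 1
Reactants: 1 ketoisophorone
Product: 2 (4S)-4-hydroxy-2,6,6-trimethylcyclohex-2-en-1-one
Conditions: RuCl[(S,S)-TsDPEN](p-cymene) (cat.), iPrOH, rt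
Reagents that add atoms: none
Why: Noyori asymmetric transfer hydrogenation should reduce only the less hindered C4 carbonyl (the other is flanked by the quaternary carbon and the methylated alkene carbon), and the (S,S) ligand is expected to give the (S)-carbinol, the future C3'.

Step 2
Reactants: 2 (S)-hydroxy enone
Product: 3 (1S,5S,6S)-5-hydroxy-1,3,3-trimethyl-7-oxabicyclo[4.1.0]heptan-2-one
Conditions: 30% H2O2, NaOH (cat.), MeOH, 0 °C
Reagents that add atoms: hydrogen peroxide, OO
Why: Weitz–Scheffer nucleophilic epoxidation in which the free hydroxyl hydrogen-bonds the hydroperoxide anion and steers it to the β-carbon on its own face, so the epoxide oxygen (the future C4' oxygen) should enter cis to the hydroxyl.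

Step 3
Reactants: 3 cis-epoxy alcohol
Product: 4 (4S,5R)-4,5-dihydroxy-2,2,6-trimethylcyclohexan-1-one
Conditions: SmI2, THF/MeOH, −90 °C
Reagents that add atoms: none
Why: reductive opening of an α,β-epoxy ketone by divalent samarium (ketyl formation, loss of the α C–O bond, protonation) leaves the β-hydroxyl untouched, so the cis-3',4'-diol is kept; the methyl-bearing carbon forms as an inconsequential mixture.

Step 4
Reactants: 4 cis-diol ketone
Product: 5 (4S,5R)-4,5-bis(tert-butyldimethylsilyloxy)-2,2,6-trimethylcyclohexan-1-one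
Conditions: TBSOTf, 2,6-lutidine, CH2Cl2, −78 to 0 °C
Reagents that add atoms: tert-butyldimethylsilyl triflate, CC(C)(C)[Si](C)(C)OS(=O)(=O)C(F)(F)F
Why: silyl ether formation at both secondary hydroxyls with a silyl triflate and a hindered pyridine base should be faster at low temperature than enolisation or β-elimination of the β-hydroxy ketone.

Step 5
Reactants: 5 bis-silyl ketone
Product: 7 (3R,4S)-3,4-bis(tert-butyldimethylsilyloxy)-2,6,6-trimethylcyclohex-1-en-1-yl triflate, via potassium enolate 6 (not isolated)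
Conditions: KN(SiMe3)2 (KHMDS), THF, −78 °C; then PhNTf2, −78 to 0 °C
Reagents that add atoms: KHMDS, C[Si](C)(C)[N-][Si](C)(C)C.[K+] (potassium of 6 only); N-phenylbis(trifluoromethanesulfonimide), O=S(=O)(N(c1ccccc1)S(=O)(=O)C(F)(F)F)C(F)(F)F
Why: enol triflate formation; the ketone has a single α-hydrogen, so one enolate forms and is O-sulfonylated at −78 °C before the β-silyloxy group can be eliminated.

Step 6
Reactants: 8 (2E)-3-methylpent-2-en-4-yn-1-ol
Product: 9 (2E,4E)-3-methyl-5-(tributylstannyl)penta-2,4-dien-1-ol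
Conditions: Bu3SnH, PdCl2(PPh3)2 (cat.), THF, 0 °C to rt
Reagents that add atoms: tributyltin hydride, CCCC[SnH](CCCC)CCCC
Why: palladium-catalysed syn-hydrostannation of the terminal alkyne should place tin on the terminal carbon and give the (E)-alkenylstannane; the trisubstituted alkene keeps the E geometry of the commercial enynol.

Step 7
Reactants: 7 enol triflate; 9 dienylstannane
Product: 10 (2E,4E)-5-[(3R,4S)-3,4-bis(tert-butyldimethylsilyloxy)-2,6,6-trimethylcyclohex-1-en-1-yl]-3-methylpenta-2,4-dien-1-ol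
Conditions: Pd2(dba)3 (cat.), AsPh3, NMP, 60 °C
Reagents that add atoms: none
Why: Stille coupling of a hindered cyclohexenyl triflate with an alkenylstannane under ligand-accelerated conditions forms the C6'–C7' bond with retention of the diene geometry and tolerates the free primary alcohol.

Step 8
Reactants: 10 dienol
Product: 11 (2E,4E)-5-[(3R,4S)-3,4-bis(tert-butyldimethylsilyloxy)-2,6,6-trimethylcyclohex-1-en-1-yl]-3-methylpenta-2,4-dienal
Conditions: MnO2, CH2Cl2, rt
Reagents that add atoms: none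
Why: allylic oxidation with MnO2 should touch only the primary dienylic alcohol because both ring oxygens are silylated.

Step 9
Reactants: 11 bis-silyl dienal
Product: 12 (2E,4E)-5-[(3R,4S)-3,4-dihydroxy-2,6,6-trimethylcyclohex-1-en-1-yl]-3-methylpenta-2,4-dienal
Conditions: Bu4NF, AcOH, THF, 0 °C to rt
Reagents that add atoms: none
Why: buffered fluoride desilylation frees the cis-diol without enolising the dienal, and doing it here avoids any fluoride or acid treatment of the finished polyene.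

Step 10
Reactants: 12 diol dienal
Product: 13 (1S,2R)-3,5,5-trimethyl-4-[(1E,3E,5E)-3-methyl-6-(4,4,5,5-tetramethyl-1,3,2-dioxaborolan-2-yl)hexa-1,3,5-trien-1-yl]cyclohex-3-ene-1,2-diol
Conditions: CrCl2, LiI, Cl2CHBpin, THF, rt
Reagents that add atoms: 2-(dichloromethyl)-4,4,5,5-tetramethyl-1,3,2-dioxaborolane, CC1(C)OB(C(Cl)Cl)OC1(C)C
Why: Takai–Utimoto boryl-olefination with the gem-dichromium reagent should convert the aldehyde into the (E)-alkenylboronate and is known to tolerate free hydroxyls.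

Step 11
Reactants: 14 propiolic acid
Product: 15 (2E)-2,3-dibromoprop-2-enoic acid
Conditions: Br2, CHCl3, 0 °C to rt, dark
Reagents that add atoms: bromine, BrBr
Why: anti addition of bromine to the alkyne gives the (E)-dibromide, in which the β-bromine is cis to the carboxyl group as the later lactonisation requires.

Step 12
Reactants: 15 dibromoacrylic acid; 8 (2E)-3-methylpent-2-en-4-yn-1-ol
Product: 17 (5Z)-3-bromo-5-[(2E)-4-hydroxy-2-methylbut-2-en-1-ylidene]furan-2(5H)-one, via enynoic acid 16 (not isolated)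
Conditions: Pd(PPh3)4 (cat.), CuI (cat.), Et3N, MeCN, rt
Reagents that add atoms: none
Why: tandem Sonogashira coupling–lactonisation of a β-haloacrylic acid: coupling occurs at the more reactive β-bromine, and the (Z)-enynoic acid closes by 5-exo-dig anti-oxymetalation and protodemetalation, which fixes the Z ylidene geometry.

Step 13
Reactants: 18 (−)-actinol
Product: 19 (4R,6R)-2,2,6-trimethyl-4-(triethylsilyloxy)cyclohexan-1-one
Conditions: TESCl, imidazole, DMF, 0 °C to rt
Reagents that add atoms: chlorotriethylsilane, CC[Si](Cl)(CC)CC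
Why: routine silyl ether formation; the carbinol stereocentre (C3 of the target) comes from the starting material.

Step 14
Reactants: 19 silyl ether ketone
Product: 21 (4R)-2,6,6-trimethyl-4-(triethylsilyloxy)cyclohex-1-en-1-yl triflate, via potassium enolate 20 (not isolated)
Conditions: KN(SiMe3)2 (KHMDS), THF, −78 °C; then PhNTf2, −78 to 0 °C
Reagents that add atoms: KHMDS, C[Si](C)(C)[N-][Si](C)(C)C.[K+] (potassium of 20 only); N-phenylbis(trifluoromethanesulfonimide), O=S(=O)(N(c1ccccc1)S(=O)(=O)C(F)(F)F)C(F)(F)F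
Why: enol triflate formation; only the methyl-bearing α-carbon carries a hydrogen, so a single tetrasubstituted enolate is trapped.

Step 15
Reactants: 21 enol triflate
Product: 22 methyl (4R)-2,6,6-trimethyl-4-(triethylsilyloxy)cyclohex-1-ene-1-carboxylate
Conditions: Pd(OAc)2 (cat.), PPh3, CO (1 atm), Et3N, MeOH/DMF, 60 °C
Reagents that add atoms: carbon monoxide, [C-]#[O+]; methanol, CO
Why: palladium-catalysed methoxycarbonylation of an enol triflate (oxidative addition, CO insertion, methanolysis) installs C7.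

Step 16
Reactants: 22 ester
Product: 23 [(4R)-2,6,6-trimethyl-4-(triethylsilyloxy)cyclohex-1-en-1-yl]methanol
Conditions: i-Bu2AlH, CH2Cl2, −78 °C
Reagents that add atoms: none
Why: hydride reduction of the conjugated ester to the allylic alcohol leaves the tetrasubstituted alkene and the silyl ether untouched.

Step 17
Reactants: 23 allylic alcohol
Product: 24 [(1R,4S,6R)-2,2,6-trimethyl-4-(triethylsilyloxy)-7-oxabicyclo[4.1.0]heptan-1-yl]methanol
Conditions: Ti(OiPr)4, D-(−)-diethyl tartrate, t-BuOOH, 4 Å MS, CH2Cl2, −20 °C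
Reagents that add atoms: tert-butyl hydroperoxide, CC(C)(C)OO
Why: Sharpless asymmetric epoxidation; the D-(−)-tartrate complex should deliver oxygen to the alkene face opposite the C3 silyloxy group (reagent control), which sets C5 and C6 as the trans, violaxanthin-type epoxide.

Step 18
Reactants: 24 epoxy alcohol
Product: 25 (1S,4S,6R)-2,2,6-trimethyl-4-(triethylsilyloxy)-7-oxabicyclo[4.1.0]heptane-1-carbaldehyde
Conditions: Dess–Martin periodinane, NaHCO3, CH2Cl2, 0 °C to rt
Reagents that add atoms: none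
Why: Dess–Martin oxidation under buffered conditions gives the non-enolisable epoxy aldehyde without opening the epoxide.

Step 19
Reactants: 25 epoxy aldehyde
Product: 26 4,4,5,5-tetramethyl-2-[(E)-2-[(1S,4S,6R)-2,2,6-trimethyl-4-(triethylsilyloxy)-7-oxabicyclo[4.1.0]heptan-1-yl]ethenyl]-1,3,2-dioxaborolane
Conditions: CH2(Bpin)2, LiTMP (lithium 2,2,6,6-tetramethylpiperidide), THF, 0 °C; then 25, −78 °C to rt
Reagents that add atoms: bis(4,4,5,5-tetramethyl-1,3,2-dioxaborolan-2-yl)methane, CC1(C)OB(CB2OC(C)(C)C(C)(C)O2)OC1(C)C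
Why: boron–Wittig olefination: the lithiated gem-diboronate adds to the aldehyde and syn B–O elimination should give the (E)-alkenylboronate (C7=C8) under non-Lewis-acidic conditions that spare the epoxide.

Step 20
Reactants: 26 epoxy alkenylboronate; 17 bromobutenolide
Product: 27 (5Z)-5-[(2E)-4-hydroxy-2-methylbut-2-en-1-ylidene]-3-[(E)-2-[(1S,4S,6R)-2,2,6-trimethyl-4-(triethylsilyloxy)-7-oxabicyclo[4.1.0]heptan-1-yl]ethenyl]furan-2(5H)-one
Conditions: Pd2(dba)3 (cat.), AsPh3, Ag2O, THF/H2O, 40 °C, dark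
Reagents that add atoms: none
Why: Suzuki–Miyaura coupling at the α-bromine of the butenolide, promoted by Ag2O in place of a strong aqueous base, joins C8 to C9 with retention of both alkene geometries.

Step 21
Reactants: 27 butenolide allylic alcohol
Product: 28 (2E,4Z)-3-methyl-4-[5-oxo-4-[(E)-2-[(1S,4S,6R)-2,2,6-trimethyl-4-(triethylsilyloxy)-7-oxabicyclo[4.1.0]heptan-1-yl]ethenyl]furan-2(5H)-ylidene]but-2-enal
Conditions: MnO2, CH2Cl2, rt, dark
Reagents that add atoms: none
Why: allylic oxidation with MnO2 is selective for the primary alcohol, and the resulting dienal makes the whole C7–C15 π-system electron-poor for the key step.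

Step 22
Reactants: 28 silyl ether
Product: 29 (2E,4Z)-4-[4-[(E)-2-[(1S,4S,6R)-4-hydroxy-2,2,6-trimethyl-7-oxabicyclo[4.1.0]heptan-1-yl]ethenyl]-5-oxofuran-2(5H)-ylidene]-3-methylbut-2-enal
Conditions: HF·pyridine, pyridine, THF, 0 °C
Reagents that add atoms: none
Why: buffered HF·pyridine desilylation removes the triethylsilyl ether in a medium that is neither basic enough to open the enol lactone nor acidic enough to open the epoxide.

Step 23
Reactants: 29 trans-3-hydroxy-5,6-epoxide
Product: 30 (2E,4Z)-4-[4-[(E)-2-[(1R,2R,4S)-2-hydroxy-2,6,6-trimethyl-7-oxabicyclo[2.2.1]heptan-1-yl]ethenyl]-5-oxofuran-2(5H)-ylidene]-3-methylbut-2-enal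
Conditions: CSA (cat.), CH2Cl2, 0 °C to rt, dark
Reagents that add atoms: none
Why: CSA protonates the epoxide oxygen and the axial C3 hydroxyl, which lies on the ring face opposite the epoxide, displaces the C6–O bond from the rear in a boat-like transition state, so one new C6–O bond bridges the cyclohexane (transannular etherification). The closest known reaction type is the acid-catalysed conversion of 4-hydroxy-1,2-epoxycyclohexanes into 7-oxabicyclo[2.2.1]heptan-2-ols, as in hydroxy-cineole formation and the 5,6-epoxy-3-ol to 3,6-epoxy-5-ol isomerisation of carotenoid end groups. The oxolane O–C3–C2–C1–C6 closes in the 5-exo-tet mode with respect to the epoxide (C5 stays outside it), and the same bond completes the second oxolane O–C3–C4–C5–C6 in the 5-endo sense. C6 is the only stereocentre that changes: it is inverted, and because the tether lets the oxygen reach C6 only from the face anti to the leaving oxygen, its configuration is fixed by the untouched C3 and C5 centres, the former epoxide oxygen becoming the endo tertiary alcohol at C5. The step needs cleavage of C6–O and not of C5–O, and it must avoid attack of the C5 oxygen on C8 (5,8-furanoid closure) and pinacol-type shifts: attack at C5 would need an oxetane, C6 is the allylic terminus, and the C7=C8 bond is conjugated to the butenolide and the dienal, which disfavours a free allyl cation so that the pre-positioned hydroxyl should win.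

Step 24
Reactants: 30 bicyclic butenolide dienal
Product: 31 (5Z)-3-[(E)-2-[(1R,2R,4S)-2-hydroxy-2,6,6-trimethyl-7-oxabicyclo[2.2.1]heptan-1-yl]ethenyl]-5-[(2E,4E)-5-iodo-2-methylpenta-2,4-dien-1-ylidene]furan-2(5H)-one
Conditions: CrCl2, CHI3, THF/dioxane, 0 °C to rt, dark
Reagents that add atoms: iodoform, IC(I)I
Why: Takai iodo-olefination with the gem-dichromium reagent should convert the aldehyde into the (E)-iodoalkene chemoselectively in the presence of the lactone and the free tertiary alcohol.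

Step 25
Reactants: 31 dienyl iodide; 13 trienylboronate
Product: 32 CNP0216838.1
Conditions: Pd(OAc)2 (cat.), SPhos, aq. K3PO4, THF, rt, dark
Reagents that add atoms: none
Why: Suzuki–Miyaura coupling of the alkenyl iodide with the alkenylboronate forms the C12'–C15' bond with retention of both geometries and tolerates the three free hydroxyls, so the polyene is completed without a final deprotection.

**Compound list**
1 | 2,6,6-trimethylcyclohex-2-ene-1,4-dione (ketoisophorone) | CC1=CC(=O)CC(C)(C)C1=O | starting material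
2 | (4S)-4-hydroxy-2,6,6-trimethylcyclohex-2-en-1-one | CC1=C[C@@H](O)CC(C)(C)C1=O | intermediate
3 | (1S,5S,6S)-5-hydroxy-1,3,3-trimethyl-7-oxabicyclo[4.1.0]heptan-2-one (epoxide cis to OH) | C[C@]12O[C@H]1[C@@H](O)CC(C)(C)C2=O | intermediate
4 | (4S,5R)-4,5-dihydroxy-2,2,6-trimethylcyclohexan-1-one (cis-diol, epimers at C6) | CC1[C@@H](O)[C@@H](O)CC(C)(C)C1=O | intermediate
5 | (4S,5R)-4,5-bis(tert-butyldimethylsilyloxy)-2,2,6-trimethylcyclohexan-1-one (epimers at C6) | CC1[C@@H](O[Si](C)(C)C(C)(C)C)[C@@H](O[Si](C)(C)C(C)(C)C)CC(C)(C)C1=O | intermediate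
6 | potassium (3R,4S)-3,4-bis(tert-butyldimethylsilyloxy)-2,6,6-trimethylcyclohex-1-en-1-olate | CC1=C([O-])C(C)(C)C[C@H](O[Si](C)(C)C(C)(C)C)[C@@H]1O[Si](C)(C)C(C)(C)C.[K+] | intermediate (not isolated)
7 | (3R,4S)-3,4-bis(tert-butyldimethylsilyloxy)-2,6,6-trimethylcyclohex-1-en-1-yl trifluoromethanesulfonate | CC1=C(OS(=O)(=O)C(F)(F)F)C(C)(C)C[C@H](O[Si](C)(C)C(C)(C)C)[C@@H]1O[Si](C)(C)C(C)(C)C | intermediate
8 | (2E)-3-methylpent-2-en-4-yn-1-ol | OC/C=C(C)/C#C | starting material
9 | (2E,4E)-3-methyl-5-(tributylstannyl)penta-2,4-dien-1-ol | OC/C=C(C)/C=C/[Sn](CCCC)(CCCC)CCCC | intermediate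
10 | (2E,4E)-5-[(3R,4S)-3,4-bis(tert-butyldimethylsilyloxy)-2,6,6-trimethylcyclohex-1-en-1-yl]-3-methylpenta-2,4-dien-1-ol | CC1=C(/C=C/C(C)=C/CO)C(C)(C)C[C@H](O[Si](C)(C)C(C)(C)C)[C@@H]1O[Si](C)(C)C(C)(C)C | intermediate
11 | (2E,4E)-5-[(3R,4S)-3,4-bis(tert-butyldimethylsilyloxy)-2,6,6-trimethylcyclohex-1-en-1-yl]-3-methylpenta-2,4-dienal | CC1=C(/C=C/C(C)=C/C=O)C(C)(C)C[C@H](O[Si](C)(C)C(C)(C)C)[C@@H]1O[Si](C)(C)C(C)(C)C | intermediate
12 | (2E,4E)-5-[(3R,4S)-3,4-dihydroxy-2,6,6-trimethylcyclohex-1-en-1-yl]-3-methylpenta-2,4-dienal | CC1=C(/C=C/C(C)=C/C=O)C(C)(C)C[C@H](O)[C@@H]1O | intermediate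
13 | (1S,2R)-3,5,5-trimethyl-4-[(1E,3E,5E)-3-methyl-6-(4,4,5,5-tetramethyl-1,3,2-dioxaborolan-2-yl)hexa-1,3,5-trien-1-yl]cyclohex-3-ene-1,2-diol | CC1=C(/C=C/C(C)=C/C=C/B2OC(C)(C)C(C)(C)O2)C(C)(C)C[C@H](O)[C@@H]1O | intermediate
14 | prop-2-ynoic acid (propiolic acid) | C#CC(=O)O | starting material
15 | (2E)-2,3-dibromoprop-2-enoic acid | OC(=O)/C(Br)=C\Br | intermediate
16 | (2E,6E)-2-bromo-8-hydroxy-6-methylocta-2,6-dien-4-ynoic acid | OC/C=C(C)/C#C/C=C(Br)\C(=O)O | intermediate (not isolated)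
17 | (5Z)-3-bromo-5-[(2E)-4-hydroxy-2-methylbut-2-en-1-ylidene]furan-2(5H)-one | OC/C=C(C)/C=C1C=C(Br)C(=O)O/1 | intermediate
18 | (4R,6R)-4-hydroxy-2,2,6-trimethylcyclohexan-1-one ((−)-actinol) | C[C@@H]1C[C@@H](O)CC(C)(C)C1=O | starting material
19 | (4R,6R)-2,2,6-trimethyl-4-(triethylsilyloxy)cyclohexan-1-one | C[C@@H]1C[C@@H](O[Si](CC)(CC)CC)CC(C)(C)C1=O | intermediate
20 | potassium (4R)-2,6,6-trimethyl-4-(triethylsilyloxy)cyclohex-1-en-1-olate | CC1=C([O-])C(C)(C)C[C@H](O[Si](CC)(CC)CC)C1.[K+] | intermediate (not isolated)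
21 | (4R)-2,6,6-trimethyl-4-(triethylsilyloxy)cyclohex-1-en-1-yl trifluoromethanesulfonate | CC1=C(OS(=O)(=O)C(F)(F)F)C(C)(C)C[C@H](O[Si](CC)(CC)CC)C1 | intermediate
22 | methyl (4R)-2,6,6-trimethyl-4-(triethylsilyloxy)cyclohex-1-ene-1-carboxylate | CC1=C(C(=O)OC)C(C)(C)C[C@H](O[Si](CC)(CC)CC)C1 | intermediate
23 | [(4R)-2,6,6-trimethyl-4-(triethylsilyloxy)cyclohex-1-en-1-yl]methanol | CC1=C(CO)C(C)(C)C[C@H](O[Si](CC)(CC)CC)C1 | intermediate
24 | [(1R,4S,6R)-2,2,6-trimethyl-4-(triethylsilyloxy)-7-oxabicyclo[4.1.0]heptan-1-yl]methanol (epoxide trans to the silyloxy group) | OC[C@@]12O[C@]1(C)C[C@@H](O[Si](CC)(CC)CC)CC2(C)C | intermediate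
25 | (1S,4S,6R)-2,2,6-trimethyl-4-(triethylsilyloxy)-7-oxabicyclo[4.1.0]heptane-1-carbaldehyde | O=C[C@@]12O[C@]1(C)C[C@@H](O[Si](CC)(CC)CC)CC2(C)C | intermediate
26 | 4,4,5,5-tetramethyl-2-[(E)-2-[(1S,4S,6R)-2,2,6-trimethyl-4-(triethylsilyloxy)-7-oxabicyclo[4.1.0]heptan-1-yl]ethenyl]-1,3,2-dioxaborolane | CC1(C)OB(/C=C/[C@@]23O[C@]2(C)C[C@@H](O[Si](CC)(CC)CC)CC3(C)C)OC1(C)C | intermediate
27 | (5Z)-5-[(2E)-4-hydroxy-2-methylbut-2-en-1-ylidene]-3-[(E)-2-[(1S,4S,6R)-2,2,6-trimethyl-4-(triethylsilyloxy)-7-oxabicyclo[4.1.0]heptan-1-yl]ethenyl]furan-2(5H)-one | OC/C=C(C)/C=C1C=C(/C=C/[C@@]23O[C@]2(C)C[C@@H](O[Si](CC)(CC)CC)CC3(C)C)C(=O)O/1 | intermediate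
28 | (2E,4Z)-3-methyl-4-[5-oxo-4-[(E)-2-[(1S,4S,6R)-2,2,6-trimethyl-4-(triethylsilyloxy)-7-oxabicyclo[4.1.0]heptan-1-yl]ethenyl]furan-2(5H)-ylidene]but-2-enal | O=C/C=C(C)/C=C1C=C(/C=C/[C@@]23O[C@]2(C)C[C@@H](O[Si](CC)(CC)CC)CC3(C)C)C(=O)O/1 | intermediate
29 | (2E,4Z)-4-[4-[(E)-2-[(1S,4S,6R)-4-hydroxy-2,2,6-trimethyl-7-oxabicyclo[4.1.0]heptan-1-yl]ethenyl]-5-oxofuran-2(5H)-ylidene]-3-methylbut-2-enal | O=C/C=C(C)/C=C1C=C(/C=C/[C@@]23O[C@]2(C)C[C@@H](O)CC3(C)C)C(=O)O/1 | intermediate
30 | (2E,4Z)-4-[4-[(E)-2-[(1R,2R,4S)-2-hydroxy-2,6,6-trimethyl-7-oxabicyclo[2.2.1]heptan-1-yl]ethenyl]-5-oxofuran-2(5H)-ylidene]-3-methylbut-2-enal | O=C/C=C(C)/C=C1C=C(/C=C/[C@@]23O[C@@H](CC2(C)C)C[C@@]3(C)O)C(=O)O/1 | intermediate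
31 | (5Z)-3-[(E)-2-[(1R,2R,4S)-2-hydroxy-2,6,6-trimethyl-7-oxabicyclo[2.2.1]heptan-1-yl]ethenyl]-5-[(2E,4E)-5-iodo-2-methylpenta-2,4-dien-1-ylidene]furan-2(5H)-one | I/C=C/C=C(C)/C=C1C=C(/C=C/[C@@]23O[C@@H](CC2(C)C)C[C@@]3(C)O)C(=O)O/1 | intermediate
32 | CNP0216838.1: (5Z)-5-[(2E,4E,6E,8E,10E)-11-[(3R,4S)-3,4-dihydroxy-2,6,6-trimethylcyclohex-1-en-1-yl]-2,9-dimethylundeca-2,4,6,8,10-pentaen-1-ylidene]-3-[(E)-2-[(1R,2R,4S)-2-hydroxy-2,6,6-trimethyl-7-oxabicyclo[2.2.1]heptan-1-yl]ethenyl]furan-2(5H)-one | CC1=C(/C=C/C(C)=C/C=C/C=C/C=C(C)/C=C2C=C(/C=C/[C@@]34O[C@@H](CC3(C)C)C[C@@]4(C)O)C(=O)O/2)C(C)(C)C[C@H](O)[C@@H]1O | target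

**Totals**
Total step count: 25. Longest linear sequence: 13 steps (18 to 32, steps 13–25).

**Steps most likely to fail**

Step 23. The C6–O bond may ionise fully before the hydroxyl arrives; the delocalised cation could then be captured by the C5 oxygen at C8 (ring-expanded 5,8-furanoid ether) or collapse by a 1,2-shift with ring contraction. The fallback sets out from 26 and comes back at 30: the bridge is closed on a small substrate in which neither the dienyl lactone nor the enal can take part, and the fragment union follows. The silyl ether of 26 is cleaved with PPTS in MeOH to 4,4,5,5-tetramethyl-2-[(E)-2-[(1S,4S,6R)-4-hydroxy-2,2,6-trimethyl-7-oxabicyclo[4.1.0]heptan-1-yl]ethenyl]-1,3,2-dioxaborolane F1. CSA in CH2Cl2 should convert it into the bicyclic alkenylboronate 4,4,5,5-tetramethyl-2-[(E)-2-[(1R,2R,4S)-2-hydroxy-2,6,6-trimethyl-7-oxabicyclo[2.2.1]heptan-1-yl]ethenyl]-1,3,2-dioxaborolane F2. Suzuki–Miyaura coupling of F2 with 17 under the conditions of step 20 gives (5Z)-5-[(2E)-4-hydroxy-2-methylbut-2-en-1-ylidene]-3-[(E)-2-[(1R,2R,4S)-2-hydroxy-2,6,6-trimethyl-7-oxabicyclo[2.2.1]heptan-1-yl]ethenyl]furan-2(5H)-one F3, and MnO2 oxidation of F3 returns 30.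

Step 2. The hydroperoxide anion may add from the face away from the hydroxyl (poor facial selectivity), or the base may isomerise the γ-hydroxy enone to the saturated 1,4-dione before epoxidation. The fallback sets out from 2 and comes back at 4. Hydrogen-bond-directed syn-dihydroxylation with stoichiometric OsO4 and TMEDA (CH2Cl2, −78 °C), which delivers both oxygens on the face of the allylic hydroxyl, gives (2S,3S,4S)-2,3,4-trihydroxy-2,6,6-trimethylcyclohexan-1-one F4. Reductive removal of the tertiary α-hydroxyl of F4 with SmI2 in THF/MeOH returns 4.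

Step 25. The aqueous base may open the enol lactone, the trienylboronate may lose boron by protonation before transmetalation, and alkene geometry may scramble. The fallback sets out from 31 and 12 and comes back at 32 by a base-free Stille union. Iodide 31 is stannylated with hexamethylditin (Me3Sn)2 and Pd(PPh3)4 (cat.) in THF to (5Z)-3-[(E)-2-[(1R,2R,4S)-2-hydroxy-2,6,6-trimethyl-7-oxabicyclo[2.2.1]heptan-1-yl]ethenyl]-5-[(2E,4E)-2-methyl-5-(trimethylstannyl)penta-2,4-dien-1-ylidene]furan-2(5H)-one F5. Aldehyde 12 is homologated by Takai iodo-olefination (CrCl2, CHI3, THF) to (1S,2R)-4-[(1E,3E,5E)-6-iodo-3-methylhexa-1,3,5-trien-1-yl]-3,5,5-trimethylcyclohex-3-ene-1,2-diol F6. Stille coupling of F5 with F6 (Pd2(dba)3, AsPh3, NMP, rt, dark) gives 32.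

Further compounds
F1 | step 23 | 4,4,5,5-tetramethyl-2-[(E)-2-[(1S,4S,6R)-4-hydroxy-2,2,6-trimethyl-7-oxabicyclo[4.1.0]heptan-1-yl]ethenyl]-1,3,2-dioxaborolane | CC1(C)OB(/C=C/[C@@]23O[C@]2(C)C[C@@H](O)CC3(C)C)OC1(C)C
F2 | step 23 | 4,4,5,5-tetramethyl-2-[(E)-2-[(1R,2R,4S)-2-hydroxy-2,6,6-trimethyl-7-oxabicyclo[2.2.1]heptan-1-yl]ethenyl]-1,3,2-dioxaborolane | CC1(C)OB(/C=C/[C@@]23O[C@@H](CC2(C)C)C[C@@]3(C)O)OC1(C)C
F3 | step 23 | (5Z)-5-[(2E)-4-hydroxy-2-methylbut-2-en-1-ylidene]-3-[(E)-2-[(1R,2R,4S)-2-hydroxy-2,6,6-trimethyl-7-oxabicyclo[2.2.1]heptan-1-yl]ethenyl]furan-2(5H)-one | OC/C=C(C)/C=C1C=C(/C=C/[C@@]23O[C@@H](CC2(C)C)C[C@@]3(C)O)C(=O)O/1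
F4 | step 2 | (2S,3S,4S)-2,3,4-trihydroxy-2,6,6-trimethylcyclohexan-1-one | C[C@]1(O)[C@@H](O)[C@@H](O)CC(C)(C)C1=O
F5 | step 25 | (5Z)-3-[(E)-2-[(1R,2R,4S)-2-hydroxy-2,6,6-trimethyl-7-oxabicyclo[2.2.1]heptan-1-yl]ethenyl]-5-[(2E,4E)-2-methyl-5-(trimethylstannyl)penta-2,4-dien-1-ylidene]furan-2(5H)-one | C[Sn](C)(C)/C=C/C=C(C)/C=C1C=C(/C=C/[C@@]23O[C@@H](CC2(C)C)C[C@@]3(C)O)C(=O)O/1
F6 | step 25 | (1S,2R)-4-[(1E,3E,5E)-6-iodo-3-methylhexa-1,3,5-trien-1-yl]-3,5,5-trimethylcyclohex-3-ene-1,2-diol | CC1=C(/C=C/C(C)=C/C=C/I)C(C)(C)C[C@H](O)[C@@H]1O
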